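The benzene ring is formed last, on a lactone that already carries C3. Ring atoms C1, O2, C3, C4, C4a and C8a are assembled first as a δ-lactone fused to a 2-pyrone. In that bicycle C4a=C8a and C8=C7 are the pyrone diene, and C8 bears an acyloxy group. One inverse-demand Diels–Alder reaction with 1,1-dimethoxyethene then adds C5 and C6(OMe); loss of CO2 and methanol gives the complete dihydroisocoumarin. The precursor is a (7R)-7-alkyl-7,8-dihydropyrano[4,3-b]pyran-2,5-dione with a 4-pivaloyloxy group and an acetate on the side-chain carbinol. It is made from (S)-1-octyn-3-ol by a vinylogous aldol, an acylketene lactonisation and a malonyl annulation.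

Key step: step 10

Remark: the target is read as (3R,6'S). In step 6 the (S)-enantiomer of BINOL is assigned by analogy with the Re-face preference of (R)-BINOL–titanium catalysts; the antipodal ligand is the remedy if Mosher ester analysis of the aldol product shows the opposite sense.

Remark on protecting groups: the pyrone oxygen carries a pivalate and the side-chain carbinol an acetate. An acyloxy group donates far less into the diene than an alkoxy group, both esters tolerate the HCl released in step 8, and both are removed together in step 11.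

Step 1
Reactants: 1 (S)-oct-1-yn-3-ol; 2 2-(3-bromopropyl)-1,3-dioxolane
Product: 4 (6S)-1-(1,3-dioxolan-2-yl)undec-4-yn-6-ol, via dilithium alkoxide acetylide 3 (not isolated)
Conditions: n-BuLi (2.1 equiv), THF, −78 → 0 °C; then 2, DMPU, 0 °C → rt; H2O quench
Reagents that add atoms: none
Why: Two equivalents of base give the alkoxide–acetylide, whose carbon terminus is far more nucleophilic than the lithium alkoxide, so SN2 alkylation of the acetylide by the primary bromide (alkylation of a propargylic alcohol dianion) attaches C1'–C3' and the masked C3 aldehyde without involving the C6' stereocenter.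

Step 2
Reactants: 4 (6S)-1-(1,3-dioxolan-2-yl)undec-4-yn-6-ol
Product: 5 (6S)-1-(1,3-dioxolan-2-yl)undecan-6-ol
Conditions: H2 (1 atm), Pd/C, Et3N (trace), EtOAc, rt
Reagents that add atoms: none
Why: Heterogeneous catalytic hydrogenation reduces the alkyne to the C4'–C5' ethylene unit, the trace of amine keeping the acetal intact and suppressing hydrogenolysis of the carbinol C–O bond, so that the (S) centre is carried through unchanged.

Step 3
Reactants: 5 (6S)-1-(1,3-dioxolan-2-yl)undecan-6-ol
Product: 6 (6S)-1-(1,3-dioxolan-2-yl)undecan-6-yl acetate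
Conditions: Ac2O, pyridine, DMAP (cat.), rt
Reagents that add atoms: acetic anhydride, CC(=O)OC(C)=O
Why: DMAP-catalysed acylation converts the secondary alcohol into an acetate, a protecting group chosen because it withstands the Lewis acid, the thermolysis and the HCl released later and is removed together with the phenol ester in the last step.

Step 4
Reactants: 6 (6S)-1-(1,3-dioxolan-2-yl)undecan-6-yl acetate
Product: 7 (6S)-12-oxododecan-6-yl acetate
Conditions: 1 M HCl, THF, rt
Reagents that add atoms: water, O
Why: Acid-catalysed hydrolysis of the cyclic acetal releases the aldehyde whose carbon becomes C3, under conditions too mild to hydrolyse a secondary acetate.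

Step 5
Reactants: 8 2,2,6-trimethyl-4H-1,3-dioxin-4-one
Product: 10 trimethyl[(2,2-dimethyl-6-methylidene-6H-1,3-dioxin-4-yl)oxy]silane, via lithium dienolate 9 (not isolated)
Conditions: LiN(iPr)2 (commercial solution), THF, −78 °C; then Me3SiCl, −78 °C → rt
Reagents that add atoms: chlorotrimethylsilane, C[Si](C)(C)Cl
Why: Kinetic deprotonation of the C6 methyl group (the gamma position of the vinylogous ester) and O-silylation of the resulting dienolate give the silyl dienol ether used as the acetoacetate gamma-nucleophile.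

Step 6
Reactants: 7 (6S)-12-oxododecan-6-yl acetate; 10 trimethyl[(2,2-dimethyl-6-methylidene-6H-1,3-dioxin-4-yl)oxy]silane
Product: 12 (6S,12R)-13-(2,2-dimethyl-4-oxo-4H-1,3-dioxin-6-yl)-12-hydroxytridecan-6-yl acetate, via O-trimethylsilyl aldol 11 (not isolated)
Conditions: Ti(OiPr)4 (10 mol %), (S)-BINOL (10 mol %), 4 Å molecular sieves, THF, −78 °C → rt; then 1 M HCl, THF, 0 °C
Reagents that add atoms: none
Why: In this catalytic enantioselective vinylogous Mukaiyama aldol reaction the chiral BINOL–titanium Lewis acid binds the aldehyde and exposes its Si face to the gamma-carbon of the dienolate, so that C3 is set as (R) by catalyst control independently of the remote C6' centre, and the acidic work-up cleaves the silyl ether.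

Step 7
Reactants: 12 (6S,12R)-13-(2,2-dimethyl-4-oxo-4H-1,3-dioxin-6-yl)-12-hydroxytridecan-6-yl acetate
Product: 14 (6S)-11-[(2R)-4,6-dioxooxan-2-yl]undecan-6-yl acetate, via acylketene 13 (not isolated)
Conditions: toluene (0.01 M), 110 °C
Reagents that add atoms: none
Why: Thermal retro-[4+2] loss of acetone from the dioxinone gives an acylketene that is captured intramolecularly by the C3 hydroxyl (six-membered lactonisation, favoured by high dilution) to form the beta-keto-delta-lactone without touching either stereocenter.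

Step 8
Reactants: 14 (6S)-11-[(2R)-4,6-dioxooxan-2-yl]undecan-6-yl acetate; 15 malonyl dichloride
Product: 16 (6S)-11-[(7R)-4-hydroxy-2,5-dioxo-7,8-dihydro-2H,5H-pyrano[4,3-b]pyran-7-yl]undecan-6-yl acetate
Conditions: ClCH2CH2Cl, 0 → 70 °C, N2 sweep
Reagents that add atoms: none
Why: The enol of the cyclic beta-keto lactone acts as a C,O-bis-nucleophile toward the bis-acid chloride, C-acylation at the carbon that becomes C8a and O-acylation of the enol oxygen on the carbon that becomes C4a closing the 4-hydroxy-2-pyrone ring, as in the known annulation of cyclic 1,3-dicarbonyl compounds with malonyl dichloride.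

Step 9
Reactants: 16 (6S)-11-[(7R)-4-hydroxy-2,5-dioxo-7,8-dihydro-2H,5H-pyrano[4,3-b]pyran-7-yl]undecan-6-yl acetate
Product: 17 (7R)-7-[(6S)-6-acetoxyundecyl]-2,5-dioxo-7,8-dihydro-2H,5H-pyrano[4,3-b]pyran-4-yl 2,2-dimethylpropanoate
Conditions: t-BuCOCl, Et3N, CH2Cl2, 0 °C
Reagents that add atoms: pivaloyl chloride, CC(C)(C)C(=O)Cl
Why: The acidic 4-hydroxyl of the pyrone (a vinylogous carboxylic acid) is O-acylated by the hindered acid chloride under mild base, giving an ester that, unlike an ether, does not raise the energy of the diene LUMO much, resists acyl transfer and later uncovers the C8 phenol without an ether cleavage.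

Step 10
Reactants: 17 (7R)-7-[(6S)-6-acetoxyundecyl]-2,5-dioxo-7,8-dihydro-2H,5H-pyrano[4,3-b]pyran-4-yl 2,2-dimethylpropanoate; 18 1,1-dimethoxyethene
Product: 21 (3R)-3-[(6S)-6-acetoxyundecyl]-6-methoxy-1-oxo-3,4-dihydro-1H-isochromen-8-yl 2,2-dimethylpropanoate, via bridged lactone adduct 19 (not isolated), via dimethoxycyclohexadiene 20 (not isolated)
Conditions: 18 (6 equiv), toluene, 110 °C, sealed tube
Reagents that add atoms: none
Why: The electron-poor pyrone of 17 undergoes an asynchronous inverse-electron-demand Diels–Alder reaction with the ketene acetal, the nucleophilic CH2 bonding to C4a (pyran position 8a) and the acetal carbon to C7 (pyran position 3) to give the 2-oxabicyclo[2.2.2]octenone 19. Retro-[4+2] loss of CO2 from 19 gives the cyclohexadiene 20, and elimination of methanol across C5–C6 aromatises it to 21. The closest known reaction type is the cycloaddition of ester-activated 2-pyrones with 1,1-dimethoxyethene, which gives alkoxybenzoates after loss of CO2 and methanol. The benzene ring closes by an intermolecular [4+2] annulation (bonds C4a–C5 and C6–C7) onto the preformed lactone ring; no stereocenter is created, and C3, which is not enolisable, is untouched. The selectivity needed is regiochemical, the new methoxy group having to land on C6, para to C8a. It is secured because C4a is beta to the C1 carbonyl and delta to the pyrone carbonyl, whereas C7 is alpha to the pyrone carbonyl; the fused lactone keeps C1 coplanar with the diene and the pivalate keeps the diene electron-poor.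

Step 11
Reactants: 21 (3R)-3-[(6S)-6-acetoxyundecyl]-6-methoxy-1-oxo-3,4-dihydro-1H-isochromen-8-yl 2,2-dimethylpropanoate
Product: 22 (3R)-8-hydroxy-3-[(6S)-6-hydroxyundecyl]-6-methoxy-3,4-dihydro-1H-isochromen-1-one
Conditions: K2CO3, MeOH, rt; then 1 M HCl
Reagents that add atoms: none
Why: Base-mediated transesterification with methanol cleaves the aryl pivalate and the secondary acetate in one operation while the phenoxide formed deactivates the lactone carbonyl, and acidification restores the phenol and recloses any lactone that opened, with C3 and C6' unaffected.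

Compound list
1 | (S)-oct-1-yn-3-ol | CCCCC[C@H](O)C#C | starting material
2 | 2-(3-bromopropyl)-1,3-dioxolane | BrCCCC1OCCO1 | starting material
3 | dilithium alkoxide acetylide of 1 | [Li+].[Li+].CCCCC[C@H]([O-])C#[C-] | intermediate
4 | (6S)-1-(1,3-dioxolan-2-yl)undec-4-yn-6-ol | CCCCC[C@H](O)C#CCCCC1OCCO1 | intermediate
5 | (6S)-1-(1,3-dioxolan-2-yl)undecan-6-ol | CCCCC[C@H](O)CCCCCC1OCCO1 | intermediate
6 | (6S)-1-(1,3-dioxolan-2-yl)undecan-6-yl acetate | CCCCC[C@H](OC(C)=O)CCCCCC1OCCO1 | intermediate
7 | (6S)-12-oxododecan-6-yl acetate | CCCCC[C@H](OC(C)=O)CCCCCC=O | intermediate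
8 | 2,2,6-trimethyl-4H-1,3-dioxin-4-one | CC1=CC(=O)OC(C)(C)O1 | starting material
9 | lithium dienolate of 8 (lithium 2,2-dimethyl-6-methylidene-6H-1,3-dioxin-4-olate) | [Li+].C=C1C=C([O-])OC(C)(C)O1 | intermediate
10 | trimethyl[(2,2-dimethyl-6-methylidene-6H-1,3-dioxin-4-yl)oxy]silane | C=C1C=C(O[Si](C)(C)C)OC(C)(C)O1 | intermediate
11 | (6S,12R)-13-(2,2-dimethyl-4-oxo-4H-1,3-dioxin-6-yl)-12-(trimethylsilyloxy)tridecan-6-yl acetate | CCCCC[C@H](OC(C)=O)CCCCC[C@@H](O[Si](C)(C)C)CC1=CC(=O)OC(C)(C)O1 | intermediate
12 | (6S,12R)-13-(2,2-dimethyl-4-oxo-4H-1,3-dioxin-6-yl)-12-hydroxytridecan-6-yl acetate | CCCCC[C@H](OC(C)=O)CCCCC[C@@H](O)CC1=CC(=O)OC(C)(C)O1 | intermediate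
13 | acylketene (6S,12R)-12-hydroxy-14,16-dioxohexadec-15-en-6-yl acetate | CCCCC[C@H](OC(C)=O)CCCCC[C@@H](O)CC(=O)C=C=O | intermediate
14 | (6S)-11-[(2R)-4,6-dioxooxan-2-yl]undecan-6-yl acetate (beta-keto-delta-lactone, drawn as the diketo tautomer) | CCCCC[C@H](OC(C)=O)CCCCC[C@@H]1CC(=O)CC(=O)O1 | intermediate
15 | malonyl dichloride | O=C(Cl)CC(Cl)=O | starting material
16 | (6S)-11-[(7R)-4-hydroxy-2,5-dioxo-7,8-dihydro-2H,5H-pyrano[4,3-b]pyran-7-yl]undecan-6-yl acetate | CCCCC[C@H](OC(C)=O)CCCCC[C@@H]1CC2=C(C(=O)O1)C(O)=CC(=O)O2 | intermediate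
17 | (7R)-7-[(6S)-6-acetoxyundecyl]-2,5-dioxo-7,8-dihydro-2H,5H-pyrano[4,3-b]pyran-4-yl 2,2-dimethylpropanoate | CCCCC[C@H](OC(C)=O)CCCCC[C@@H]1CC2=C(C(=O)O1)C(OC(=O)C(C)(C)C)=CC(=O)O2 | intermediate
18 | 1,1-dimethoxyethene | C=C(OC)OC | starting material
19 | bridged Diels–Alder adduct of 17 and 18: a C7–C(=O)–O–C4a lactone bridge across the ring C4a–C5H2–C6(OMe)2–C7H–C8(OPiv)=C8a (isocoumarin numbering), formed as both facial isomers at the bridgeheads | CCCCC[C@H](OC(C)=O)CCCCC[C@@H]1CC23CC(OC)(OC)C(C(=O)O2)C(OC(=O)C(C)(C)C)=C3C(=O)O1 | intermediate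
20 | (3R)-3-[(6S)-6-acetoxyundecyl]-6,6-dimethoxy-1-oxo-3,4,5,6-tetrahydro-1H-isochromen-8-yl 2,2-dimethylpropanoate | CCCCC[C@H](OC(C)=O)CCCCC[C@@H]1CC2=C(C(=O)O1)C(OC(=O)C(C)(C)C)=CC(OC)(OC)C2 | intermediate
21 | (3R)-3-[(6S)-6-acetoxyundecyl]-6-methoxy-1-oxo-3,4-dihydro-1H-isochromen-8-yl 2,2-dimethylpropanoate | CCCCC[C@H](OC(C)=O)CCCCC[C@@H]1Cc2cc(OC)cc(OC(=O)C(C)(C)C)c2C(=O)O1 | intermediate
22 | (3R)-8-hydroxy-3-[(6S)-6-hydroxyundecyl]-6-methoxy-3,4-dihydro-1H-isochromen-1-one | CCCCC[C@H](O)CCCCC[C@@H]1Cc2cc(OC)cc(O)c2C(=O)O1 | target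

Total steps: 11. Longest linear sequence: 10 steps (steps 1–4 and 6–11, from 1 to 22); step 5 is a one-step branch.

Steps most likely to fail

Step 10. The cycloaddition may be slower than the thermal self-condensation of the ketene acetal, or the pyrone pivalate may pass its acyl group to the methanol set free, so that the pyrone is consumed without ring formation. The fallback takes the benzene ring from a benzoic acid; it sets out from 7 and comes back to the route at 22. Corey–Chaykovsky methylenation of 7 (trimethylsulfonium iodide, n-BuLi, THF, −10 °C) should give the terminal epoxide (6S)-11-(oxiran-2-yl)undecan-6-yl acetate F1 as both epimers at the oxirane carbon. Hydrolytic kinetic resolution with the enantiomer of Co(salen)(OAc) that hydrolyses the (2S)-oxirane (0.55 equiv H2O) should leave (6S)-11-[(2R)-oxiran-2-yl]undecan-6-yl acetate F2. Carboxylate-directed ortho C–H alkylation of 2,4-dimethoxybenzoic acid with F2 (Pd(OAc)2, N-acetyl-tert-leucine, KOAc, (CF3)2CHOH, 75 °C) opens the epoxide at its CH2 group with retention at the carbinol carbon and lactonises in the same flask. It should give (6S)-11-[(3R)-6,8-dimethoxy-1-oxo-3,4-dihydro-1H-isochromen-3-yl]undecan-6-yl acetate F3. BCl3 (CH2Cl2, −78 → 0 °C) cleaves only the C8 methyl ether, which chelates to the C1 carbonyl, to give (6S)-11-[(3R)-8-hydroxy-6-methoxy-1-oxo-3,4-dihydro-1H-isochromen-3-yl]undecan-6-yl acetate F4. Methanolysis of the acetate (K2CO3, MeOH, then 1 M HCl) then gives 22.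

Step 8. Acylation by malonyl dichloride may stop at the enol oxygen or be overtaken by self-condensation of the acid chloride, leaving oligomeric enol malonates instead of the pyrone. The fallback closes the pyrone in two stages; it sets out from 14 and comes back at 16. C-Acylation of 14 with monomethyl malonate (DCC, DMAP, CH2Cl2; O-acylation followed by the DMAP-catalysed O-to-C acyl shift known for 4-hydroxy-5,6-dihydropyran-2-ones) should give methyl 3-{(6R)-6-[(6S)-6-acetoxyundecyl]-4-hydroxy-2-oxo-5,6-dihydro-2H-pyran-3-yl}-3-oxopropanoate F5. Heating F5 in toluene with catalytic TsOH closes the enol oxygen onto the methyl ester with loss of methanol to give 16.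

Step 6. Facial selectivity of the catalyst may be incomplete with the unbranched aldehyde. The C3 epimer would then be carried along, because its difference from 12 lies at a centre remote from C6' and cannot be removed by chromatography. The fallback sets C3 by ketone hydrogenation; it sets out from 7 and comes back at 14, so that steps 5–7 are not needed. Roskamp homologation of 7 (ethyl diazoacetate, SnCl2 cat., CH2Cl2) should give ethyl (9S)-9-acetoxy-3-oxotetradecanoate F6. Noyori hydrogenation (RuCl2[(R)-BINAP], H2, EtOH), whose sense for 3-oxoalkanoates is established, should give ethyl (3R,9S)-9-acetoxy-3-hydroxytetradecanoate F7. Acetylation (Ac2O, pyridine, DMAP) gives ethyl (3R,9S)-3,9-diacetoxytetradecanoate F8. Intramolecular Claisen (Dieckmann) condensation of the enolate of the C3 acetate onto the ethyl ester (LiN(SiMe3)2, THF, −78 °C) then closes the beta-keto-delta-lactone 14.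

Further compounds
F1 | step 10 | (6S)-11-(oxiran-2-yl)undecan-6-yl acetate, both epimers at the oxirane carbon | CCCCC[C@H](OC(C)=O)CCCCCC1CO1
F2 | step 10 | (6S)-11-[(2R)-oxiran-2-yl]undecan-6-yl acetate | CCCCC[C@H](OC(C)=O)CCCCC[C@@H]1CO1
F3 | step 10 | (6S)-11-[(3R)-6,8-dimethoxy-1-oxo-3,4-dihydro-1H-isochromen-3-yl]undecan-6-yl acetate | CCCCC[C@H](OC(C)=O)CCCCC[C@@H]1Cc2cc(OC)cc(OC)c2C(=O)O1
F4 | step 10 | (6S)-11-[(3R)-8-hydroxy-6-methoxy-1-oxo-3,4-dihydro-1H-isochromen-3-yl]undecan-6-yl acetate | CCCCC[C@H](OC(C)=O)CCCCC[C@@H]1Cc2cc(OC)cc(O)c2C(=O)O1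
F5 | step 8 | methyl 3-{(6R)-6-[(6S)-6-acetoxyundecyl]-4-hydroxy-2-oxo-5,6-dihydro-2H-pyran-3-yl}-3-oxopropanoate | CCCCC[C@H](OC(C)=O)CCCCC[C@@H]1CC(O)=C(C(=O)CC(=O)OC)C(=O)O1
F6 | step 6 | ethyl (9S)-9-acetoxy-3-oxotetradecanoate | CCCCC[C@H](OC(C)=O)CCCCCC(=O)CC(=O)OCC
F7 | step 6 | ethyl (3R,9S)-9-acetoxy-3-hydroxytetradecanoate | CCCCC[C@H](OC(C)=O)CCCCC[C@@H](O)CC(=O)OCC
F8 | step 6 | ethyl (3R,9S)-3,9-diacetoxytetradecanoate | CCCCC[C@H](OC(C)=O)CCCCC[C@@H](OC(C)=O)CC(=O)OCC
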